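**Retrosynthetic overview**

1. The route rests on the benzene ring C4a–C5–C6–C7–C8–C8a: all six positions are substituted, with oxygen on C5, C7 and C8a and three different carbon groups on C4a (the C4 ketone), C6 (prenyl) and C8 (hexanoate chain). Substitution of a phloroglucinol cannot sort these, so the ring is built last from acyclic carbons.
2. Target 34 comes from its O7 silyl ether 33. Ring 33 is cut at C5–C6, C7–C8 and C4a–C5 into diazo ketone 23 (which gives a vinylketene containing the C8a=C4a alkene) and siloxyalkyne 28.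
3. Diazo ketone 23 comes from ketone 20 by diazo transfer. Ketone 20 comes from acid chloride 14 and alkylzinc 19, which carries the side-chain centre of lactone 15.
4. Acid chloride 14 comes from a syn-aldol (1 + 2), an oxalate Claisen condensation and a cyclodehydration, which set cis C2/C3. Alkyne 28 comes from acid 24 through an ynolate.
5. Ring order: the dihydropyranone ring (O1, C2, C3, C4, C4a, C8a) is closed first in step 6, and the benzene ring is closed last in step 14.

Key step: step 14

Remark on the chemistry: chroman numbering is used for the target. The side-chain centre keeps one spatial arrangement from lactone 15 to the target; it is written S only in ketone 20 because the substituent priorities change there.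

**Route**

Step 1
Reactants: 1 (4S)-4-benzyl-3-propanoyl-1,3-oxazolidin-2-one; 2 acetaldehyde
Product: 4 (4S)-4-benzyl-3-[(2S,3R)-3-hydroxy-2-methylbutanoyl]-1,3-oxazolidin-2-one, via boron enolate 3 (not isolated)
Conditions: Bu2BOTf, i-Pr2NEt, CH2Cl2, −78 → 0 °C; MeCHO, −78 → 0 °C; pH 7 buffer, MeOH, 30% H2O2, 0 °C
Reagents that add atoms: none
Why: Evans syn-aldol reaction: the Z boron enolate 3 adds to acetaldehyde through a chair Zimmerman–Traxler transition state on the enolate face away from the benzyl group, which should set C2 as S and C3 as R (syn).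

Step 2
Reactants: 4 (4S)-4-benzyl-3-[(2S,3R)-3-hydroxy-2-methylbutanoyl]-1,3-oxazolidin-2-one
Product: 5 (2S,3R)-3-hydroxy-N-methoxy-N,2-dimethylbutanamide
Conditions: MeONHMe·HCl, AlMe3, CH2Cl2, −20 → 0 °C; 1 M HCl
Reagents that add atoms: N,O-dimethylhydroxylamine hydrochloride, CNOC.Cl
Why: Weinreb transamidation: the aluminium amide, anchored by the C3 hydroxyl as its aluminium alkoxide, attacks the exocyclic imide carbonyl and releases the auxiliary without touching either stereocentre.

Step 3
Reactants: 5 (2S,3R)-3-hydroxy-N-methoxy-N,2-dimethylbutanamide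
Product: 6 (2S,3R)-3-[tert-butyl(dimethyl)silyl]oxy-N-methoxy-N,2-dimethylbutanamide
Conditions: TBSCl, imidazole, DMF, rt
Reagents that add atoms: tert-butyl(chloro)dimethylsilane, CC(C)(C)[Si](C)(C)Cl
Why: Standard silylation of a secondary alcohol, so that the later enolate chemistry meets no free hydroxyl and no retro-aldol path.

Step 4
Reactants: 6 (2S,3R)-3-[tert-butyl(dimethyl)silyl]oxy-N-methoxy-N,2-dimethylbutanamide
Product: 7 (3S,4R)-4-[tert-butyl(dimethyl)silyl]oxy-3-methylpentan-2-one
Conditions: MeMgBr, THF, 0 °C; aq. NH4Cl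
Reagents that add atoms: methylmagnesium bromide, C[Mg]Br
Why: Weinreb ketone synthesis: the chelated tetrahedral magnesium adduct survives until work-up, so one methyl group is delivered and the α-stereocentre is not enolised.

Step 5
Reactants: 7 (3S,4R)-4-[tert-butyl(dimethyl)silyl]oxy-3-methylpentan-2-one; 8 di-tert-butyl oxalate
Product: 10 tert-butyl (5S,6R)-6-[tert-butyl(dimethyl)silyl]oxy-5-methyl-2,4-dioxoheptanoate, via lithium enolate 9 (not isolated)
Conditions: LiN(SiMe3)2 (2.2 equiv), THF, −78 °C; 8, −78 → 0 °C; aq. NH4Cl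
Reagents that add atoms: none
Why: Crossed Claisen condensation: the hindered amide base removes a methyl proton (kinetic enolate 9), the non-enolisable oxalate acylates it, and the product rests as its diketonate, which protects C5 from epimerisation.

Step 6
Reactants: 10 tert-butyl (5S,6R)-6-[tert-butyl(dimethyl)silyl]oxy-5-methyl-2,4-dioxoheptanoate
Product: 13 (2R,3S)-2,3-dimethyl-4-oxo-3,4-dihydro-2H-pyran-6-carboxylic acid, via hydroxy diketo ester 11 (not isolated), via tert-butyl pyranone ester 12 (not isolated)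
Conditions: CF3CO2H, CH2Cl2, 0 °C → rt
Reagents that add atoms: none
Why: Acid-mediated desilylation and cyclodehydration: the freed C6 hydroxyl adds to the C2 ketone to give a six-membered hemiketal that loses water to the vinylogous ester, the same acid then cleaves the tert-butyl ester, and since no bond at either stereocentre is broken the syn-aldol pattern should appear as the cis-2,3-dimethyl ring.

Step 7
Reactants: 13 (2R,3S)-2,3-dimethyl-4-oxo-3,4-dihydro-2H-pyran-6-carboxylic acid
Product: 14 (2R,3S)-2,3-dimethyl-4-oxo-3,4-dihydro-2H-pyran-6-carbonyl chloride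
Conditions: (COCl)2, DMF (cat.), CH2Cl2, 0 °C → rt; concentrate, use crude
Reagents that add atoms: oxalyl chloride, ClC(=O)C(=O)Cl
Why: Acid chloride formation through the Vilsmeier-type chloroiminium species under mild, non-basic conditions that should leave the enolisable C3 centre alone.

Step 8
Reactants: 15 (4R)-4-propyloxolan-2-one
Product: 18 methyl (3R)-3-(iodomethyl)hexanoate, via silyl ester 16 (not isolated), via iodo acid 17 (not isolated)
Conditions: Me3SiI, CH2Cl2, 0 °C → rt; then MeOH, rt
Reagents that add atoms: iodotrimethylsilane, C[Si](C)(C)I; methanol, CO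
Why: Silyl iodide opening of a lactone: iodide attacks the O-bearing CH2 in SN2 fashion (not the stereocentre), and the silyl ester 16 is methanolysed and then esterified (Fischer) by the hydrogen iodide set free.

Step 9
Reactants: 18 methyl (3R)-3-(iodomethyl)hexanoate; 14 (2R,3S)-2,3-dimethyl-4-oxo-3,4-dihydro-2H-pyran-6-carbonyl chloride
Product: 20 methyl (3S)-3-{2-[(2R,3S)-2,3-dimethyl-4-oxo-3,4-dihydro-2H-pyran-6-yl]-2-oxoethyl}hexanoate, via alkylzinc iodide 19 (not isolated)
Conditions: 18, Zn dust (activated by BrCH2CH2Br, Me3SiCl), THF, 40 °C; then 14, Pd(PPh3)4 (5 mol %), THF, 0 °C → rt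
Reagents that add atoms: none
Why: Negishi acylation: zinc inserts into the primary C–I bond, and the alkylzinc 19, inert towards ester and enone, transfers its alkyl group to the acylpalladium species formed from 14 and zerovalent palladium.

Step 10
Reactants: 20 methyl (3S)-3-{2-[(2R,3S)-2,3-dimethyl-4-oxo-3,4-dihydro-2H-pyran-6-yl]-2-oxoethyl}hexanoate
Product: 22 methyl (3R)-3-{1-[(2R,3S)-2,3-dimethyl-4-oxo-3,4-dihydro-2H-pyran-6-yl]-4,4,4-trifluoro-1,3-dioxobutan-2-yl}hexanoate (epimers at the new carbon and enol forms; used crude), via lithium enolate 21 (not isolated)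
Conditions: LiN(SiMe3)2 (1.1 equiv), THF, −78 °C; CF3CO2CH2CF3, −78 °C; dilute HCl
Reagents that add atoms: 2,2,2-trifluoroethyl trifluoroacetate, O=C(OCC(F)(F)F)C(F)(F)F
Why: First half of the detrifluoroacetylative diazo transfer: the ketone CH2 is the most acidic position, so its lithium enolate 21 should form selectively at −78 °C and undergo Claisen-type C-acylation by the trifluoroethyl ester.

Step 11
Reactants: 22 methyl (3R)-3-{1-[(2R,3S)-2,3-dimethyl-4-oxo-3,4-dihydro-2H-pyran-6-yl]-4,4,4-trifluoro-1,3-dioxobutan-2-yl}hexanoate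
Product: 23 methyl (3R)-3-{1-diazo-2-[(2R,3S)-2,3-dimethyl-4-oxo-3,4-dihydro-2H-pyran-6-yl]-2-oxoethyl}hexanoate
Conditions: 4-AcNHC6H4SO2N3, Et3N, H2O (1 equiv), MeCN, rt
Reagents that add atoms: 4-acetamidobenzenesulfonyl azide, CC(=O)Nc1ccc(cc1)S(=O)(=O)N=[N+]=[N-]
Why: Regitz-type deacylative diazo transfer: the diketone enolate adds to the terminal nitrogen of the sulfonyl azide and the adduct fragments with transfer of the trifluoroacetyl group to the sulfonamide nitrogen, under amine conditions too mild to epimerise C3.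

Step 12
Reactants: 24 4-methylpent-3-enoic acid
Product: 25 methyl 4-methylpent-3-enoate
Conditions: MeI, K2CO3, DMF, rt
Reagents that add atoms: iodomethane, CI
Why: SN2 O-alkylation of the carboxylate, chosen over acid-catalysed esterification, which would lactonise this β,γ-unsaturated acid.

Step 13
Reactants: 25 methyl 4-methylpent-3-enoate
Product: 28 triisopropyl[(5-methylhex-4-en-1-yn-1-yl)oxy]silane, via dibromo enolate 26 (not isolated), via lithium ynolate 27 (not isolated)
Conditions: CH2Br2, lithium 2,2,6,6-tetramethylpiperidide, THF, −78 °C; 25; n-BuLi, −78 °C → rt; i-Pr3SiCl, −78 °C → rt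
Reagents that add atoms: dibromomethane, BrCBr; chlorotri(propan-2-yl)silane, CC(C)[Si](Cl)(C(C)C)C(C)C
Why: Kowalski ester homologation stopped at the ynolate: addition of dibromomethyllithium and loss of methoxide give 26, bromine–lithium exchange triggers the 1,2-shift to ynolate 27, and the bulky silyl chloride reacts at oxygen.

Step 14
Reactants: 23 methyl (3R)-3-{1-diazo-2-[(2R,3S)-2,3-dimethyl-4-oxo-3,4-dihydro-2H-pyran-6-yl]-2-oxoethyl}hexanoate; 28 triisopropyl[(5-methylhex-4-en-1-yn-1-yl)oxy]silane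
Product: 33 methyl (3R)-3-[(2R,3S)-5-hydroxy-2,3-dimethyl-6-(3-methylbut-2-en-1-yl)-4-oxo-7-[tri(propan-2-yl)silyl]oxy-3,4-dihydro-2H-chromen-8-yl]hexanoate, via vinylketene 29 (not isolated), via vinylcyclobutenone 30 (not isolated), via dienylketene 31 (not isolated), via cyclohexadienone 32 (not isolated)
Conditions: 28 (2 equiv), degassed ClCH2CH2Cl, hν (440 nm LED), −20 °C → rt; then 80 °C
Reagents that add atoms: none
Why: Danheiser benzannulation in its photochemical form: excitation of the diazo ketone expels N2 and the pyranonyl group migrates to the former diazo carbon (Wolff rearrangement), which gives vinylketene 29 whose alkene is the C8a=C4a bond of the dihydropyranone. The nucleophilic, prenyl-bearing carbon of the ynol silyl ether attacks the ketene carbon and [2+2] closure gives cyclobutenone 30 (bonds C5–C6 and C7–C8); on warming, conrotatory four-electron opening gives dienylketene 31, whose thermal disrotatory six-electron electrocyclisation closes the benzene ring at C5–C4a, and enolisation of dienone 32 delivers phenol 33. The closest known reaction type is the benzannulation of alkenyl and heteroaryl α-diazo ketones with siloxyalkynes to resorcinol monosilyl ethers; the present ketene is more substituted than usual. No lasting stereocentre is formed (the sp3 centres of 30 and 32 vanish), and C2, C3 and the side-chain centre are not touched because the conditions are neutral and non-enolising. The regiochemistry needed, prenyl on C6 between the free, ketone-bonded C5 hydroxyl and the C7 silyl ether, follows from the polarisation of the siloxyalkyne, while O1 on C8a and the chain on C8 are fixed by the connectivity of 23. The least secure selectivity is Wolff migration against 1,2-hydrogen shift of the carbene to the neighbouring tertiary C–H, which long-wavelength irradiation at low temperature and an excess of the alkyne are meant to favour.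

Step 15
Reactants: 33 methyl (3R)-3-[(2R,3S)-5-hydroxy-2,3-dimethyl-6-(3-methylbut-2-en-1-yl)-4-oxo-7-[tri(propan-2-yl)silyl]oxy-3,4-dihydro-2H-chromen-8-yl]hexanoate
Product: 34 methyl (3R)-3-[(2R,3S)-5,7-dihydroxy-2,3-dimethyl-6-(3-methylbut-2-en-1-yl)-4-oxo-3,4-dihydro-2H-chromen-8-yl]hexanoate
Conditions: HF·pyridine, pyridine, THF, 0 °C → rt
Reagents that add atoms: none
Why: Fluoride-mediated cleavage of the aryl silyl ether under buffered, weakly acidic conditions, which should spare the base-sensitive cis-chromanone, the methyl ester and the prenyl group.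

**Compound list**

1 | (4S)-4-benzyl-3-propanoyl-1,3-oxazolidin-2-one | CCC(=O)N1[C@@H](Cc2ccccc2)COC1=O | starting material
2 | acetaldehyde | CC=O | starting material
3 | (4S)-4-benzyl-3-[(1Z)-1-(dibutylboranyloxy)prop-1-en-1-yl]-1,3-oxazolidin-2-one | C/C=C(\OB(CCCC)CCCC)N1[C@@H](Cc2ccccc2)COC1=O | intermediate
4 | (4S)-4-benzyl-3-[(2S,3R)-3-hydroxy-2-methylbutanoyl]-1,3-oxazolidin-2-one | C[C@@H](O)[C@H](C)C(=O)N1[C@@H](Cc2ccccc2)COC1=O | intermediate
5 | (2S,3R)-3-hydroxy-N-methoxy-N,2-dimethylbutanamide | C[C@@H](O)[C@H](C)C(=O)N(C)OC | intermediate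
6 | (2S,3R)-3-[tert-butyl(dimethyl)silyl]oxy-N-methoxy-N,2-dimethylbutanamide | C[C@@H](O[Si](C)(C)C(C)(C)C)[C@H](C)C(=O)N(C)OC | intermediate
7 | (3S,4R)-4-[tert-butyl(dimethyl)silyl]oxy-3-methylpentan-2-one | C[C@@H](O[Si](C)(C)C(C)(C)C)[C@H](C)C(C)=O | intermediate
8 | di-tert-butyl oxalate | CC(C)(C)OC(=O)C(=O)OC(C)(C)C | starting material
9 | lithium (3S,4R)-4-[tert-butyl(dimethyl)silyl]oxy-3-methylpent-1-en-2-olate | C[C@@H](O[Si](C)(C)C(C)(C)C)[C@H](C)C(=C)[O-].[Li+] | intermediate
10 | tert-butyl (5S,6R)-6-[tert-butyl(dimethyl)silyl]oxy-5-methyl-2,4-dioxoheptanoate | C[C@@H](O[Si](C)(C)C(C)(C)C)[C@H](C)C(=O)CC(=O)C(=O)OC(C)(C)C | intermediate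
11 | tert-butyl (5S,6R)-6-hydroxy-5-methyl-2,4-dioxoheptanoate | C[C@@H](O)[C@H](C)C(=O)CC(=O)C(=O)OC(C)(C)C | intermediate
12 | tert-butyl (2R,3S)-2,3-dimethyl-4-oxo-3,4-dihydro-2H-pyran-6-carboxylate | CC(C)(C)OC(=O)C1=CC(=O)[C@@H](C)[C@@H](C)O1 | intermediate
13 | (2R,3S)-2,3-dimethyl-4-oxo-3,4-dihydro-2H-pyran-6-carboxylic acid | OC(=O)C1=CC(=O)[C@@H](C)[C@@H](C)O1 | intermediate
14 | (2R,3S)-2,3-dimethyl-4-oxo-3,4-dihydro-2H-pyran-6-carbonyl chloride | ClC(=O)C1=CC(=O)[C@@H](C)[C@@H](C)O1 | intermediate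
15 | (4R)-4-propyloxolan-2-one | CCC[C@H]1COC(=O)C1 | starting material
16 | trimethylsilyl (3R)-3-(iodomethyl)hexanoate | CCC[C@H](CC(=O)O[Si](C)(C)C)CI | intermediate
17 | (3R)-3-(iodomethyl)hexanoic acid | CCC[C@H](CC(=O)O)CI | intermediate
18 | methyl (3R)-3-(iodomethyl)hexanoate | CCC[C@H](CC(=O)OC)CI | intermediate
19 | [(2R)-2-(2-methoxy-2-oxoethyl)pentyl]zinc iodide | CCC[C@H](CC(=O)OC)C[Zn]I | intermediate
20 | methyl (3S)-3-{2-[(2R,3S)-2,3-dimethyl-4-oxo-3,4-dihydro-2H-pyran-6-yl]-2-oxoethyl}hexanoate | CCC[C@H](CC(=O)OC)CC(=O)C1=CC(=O)[C@@H](C)[C@@H](C)O1 | intermediate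
21 | lithium (3R)-1-[(2R,3S)-2,3-dimethyl-4-oxo-3,4-dihydro-2H-pyran-6-yl]-3-(2-methoxy-2-oxoethyl)hex-1-en-1-olate (alkene geometry not defined) | CCC[C@H](CC(=O)OC)C=C([O-])C1=CC(=O)[C@@H](C)[C@@H](C)O1.[Li+] | intermediate
22 | methyl (3R)-3-{1-[(2R,3S)-2,3-dimethyl-4-oxo-3,4-dihydro-2H-pyran-6-yl]-4,4,4-trifluoro-1,3-dioxobutan-2-yl}hexanoate (epimers at C2 of the butanyl unit) | CCC[C@H](CC(=O)OC)C(C(=O)C(F)(F)F)C(=O)C1=CC(=O)[C@@H](C)[C@@H](C)O1 | intermediate
23 | methyl (3R)-3-{1-diazo-2-[(2R,3S)-2,3-dimethyl-4-oxo-3,4-dihydro-2H-pyran-6-yl]-2-oxoethyl}hexanoate | CCC[C@H](CC(=O)OC)C(=[N+]=[N-])C(=O)C1=CC(=O)[C@@H](C)[C@@H](C)O1 | intermediate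
24 | 4-methylpent-3-enoic acid | CC(C)=CCC(=O)O | starting material
25 | methyl 4-methylpent-3-enoate | CC(C)=CCC(=O)OC | intermediate
26 | lithium 1,1-dibromo-5-methylhexa-1,4-dien-2-olate | [Li+].[O-]C(CC=C(C)C)=C(Br)Br | intermediate
27 | lithium 5-methylhex-4-en-1-yn-1-olate | [Li+].[O-]C#CCC=C(C)C | intermediate
28 | triisopropyl[(5-methylhex-4-en-1-yn-1-yl)oxy]silane | CC(C)=CCC#CO[Si](C(C)C)(C(C)C)C(C)C | intermediate
29 | methyl (3R)-3-{1-[(2R,3S)-2,3-dimethyl-4-oxo-3,4-dihydro-2H-pyran-6-yl]-2-oxoethenyl}hexanoate | CCC[C@H](CC(=O)OC)C(=C=O)C1=CC(=O)[C@@H](C)[C@@H](C)O1 | intermediate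
30 | methyl (3R)-3-{1-[(2R,3S)-2,3-dimethyl-4-oxo-3,4-dihydro-2H-pyran-6-yl]-3-(3-methylbut-2-en-1-yl)-4-oxo-2-[tri(propan-2-yl)silyl]oxycyclobut-2-en-1-yl}hexanoate (epimers at the ring carbon C1) | CCC[C@H](CC(=O)OC)C1(C(=O)C(CC=C(C)C)=C1O[Si](C(C)C)(C(C)C)C(C)C)C2=CC(=O)[C@@H](C)[C@@H](C)O2 | intermediate
31 | methyl (3R)-3-{(1E)-1-[(2R,3S)-2,3-dimethyl-4-oxo-3,4-dihydro-2H-pyran-6-yl]-3-(3-methylbut-2-en-1-yl)-4-oxo-2-[tri(propan-2-yl)silyl]oxybuta-1,3-dien-1-yl}hexanoate | CCC[C@H](CC(=O)OC)/C(C2=CC(=O)[C@@H](C)[C@@H](C)O2)=C(O[Si](C(C)C)(C(C)C)C(C)C)/C(CC=C(C)C)=C=O | intermediate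
32 | methyl (3R)-3-[(2R,3S)-2,3-dimethyl-6-(3-methylbut-2-en-1-yl)-4,5-dioxo-7-[tri(propan-2-yl)silyl]oxy-3,4,4a,5-tetrahydro-2H-chromen-8-yl]hexanoate (C4a not defined) | CCC[C@H](CC(=O)OC)C1=C2O[C@H](C)[C@H](C)C(=O)C2C(=O)C(CC=C(C)C)=C1O[Si](C(C)C)(C(C)C)C(C)C | intermediate
33 | methyl (3R)-3-[(2R,3S)-5-hydroxy-2,3-dimethyl-6-(3-methylbut-2-en-1-yl)-4-oxo-7-[tri(propan-2-yl)silyl]oxy-3,4-dihydro-2H-chromen-8-yl]hexanoate | CCC[C@H](CC(=O)OC)c1c(O[Si](C(C)C)(C(C)C)C(C)C)c(CC=C(C)C)c(O)c2c1O[C@H](C)[C@H](C)C2=O | intermediate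
34 | methyl (3R)-3-[(2R,3S)-5,7-dihydroxy-2,3-dimethyl-6-(3-methylbut-2-en-1-yl)-4-oxo-3,4-dihydro-2H-chromen-8-yl]hexanoate | CCC[C@H](CC(=O)OC)c1c(O)c(CC=C(C)C)c(O)c2c1O[C@H](C)[C@H](C)C2=O | target

**Step count**

Total: 15 steps. Longest linear sequence: 12 steps (1, 2, 3, 4, 5, 6, 7, 9, 10, 11, 14, 15).

**Steps most likely to fail**

1. Step 14. After loss of nitrogen, hydrogen migration from the neighbouring tertiary carbon to the carbene centre (giving a conjugated enone) may outrun the Wolff shift. The hindered, disubstituted ketene may also add to the alkyne slowly and be lost to dimerisation. The fallback sets out from acid chloride 14 and comes back at 33. Acid chloride 14 with Me3SiCHN2 (MeCN–THF, 0 °C) should give diazomethyl ketone F1, whose diazo carbon has no neighbouring C–H and which belongs to the substrate class for which this benzannulation is established. Irradiation of F1 with 28 and heating, as in step 14, should give the C8-unsubstituted chromanone F2. Vilsmeier formylation (POCl3, DMF) at C8, the only free and most activated ring position, should give aldehyde F3. Wittig olefination with Ph3P=CHCO2Me should give cinnamate F4. Copper-catalysed asymmetric conjugate addition of PrMgBr (CuBr·SMe2, chiral ferrocenyl diphosphine, t-BuOMe, −75 °C) should then give 33. The ligand enantiomer is chosen to deliver the 3R centre, and the first equivalent of Grignard reagent turns the C5 phenol into a magnesium phenoxide that chelates and shields the C4 ketone. The price is that the side-chain centre is then set by the catalyst and no longer taken from lactone 15.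

2. Step 10. Enolisation may not stay at the ketone CH2: proton exchange at C3 of the pyranone would convert the cis ring into the more stable trans ring, and C-acylation of the β-branched enolate may be slow. The fallback sets out from ketone 20 and comes back at diazo ketone 23, bypassing steps 10 and 11. Heating 20 with Me2NCH(OMe)2 (toluene, 80 °C) should give enaminone F5 without any metal enolate. Diazo transfer from 4-acetamidobenzenesulfonyl azide to the enaminone (CH2Cl2, rt) goes through a triazoline that sheds the sulfonyl formamidine and should give 23.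

3. Step 13. The amide base or the carbenoid may deprotonate the doubly activated α-CH2 of the β,γ-unsaturated ester and not add to the carbonyl group, which would lead to a dienolate and double-bond migration. The fallback sets out from ester 25 and comes back at ynolate 27, and so at 28. Reduction of 25 with i-Bu2AlH (CH2Cl2, −78 °C) should give aldehyde F6. Corey–Fuchs olefination (CBr4, PPh3) should give dibromoalkene F7. n-BuLi (2 equiv) should convert F7 into alkynyllithium F8, which is oxidised in the same flask by LiOOt-Bu (from t-BuOOH and LiN(SiMe3)2) to ynolate 27 and silylated as in step 13.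

**Further compounds**

F1 | step 14 | (2R,3S)-6-(diazoacetyl)-2,3-dimethyl-2,3-dihydro-4H-pyran-4-one | [N-]=[N+]=CC(=O)C1=CC(=O)[C@@H](C)[C@@H](C)O1
F2 | step 14 | (2R,3S)-5-hydroxy-2,3-dimethyl-6-(3-methylbut-2-en-1-yl)-7-[tri(propan-2-yl)silyl]oxy-2,3-dihydro-4H-chromen-4-one | CC(C)=CCc1c(O[Si](C(C)C)(C(C)C)C(C)C)cc2O[C@H](C)[C@H](C)C(=O)c2c1O
F3 | step 14 | (2R,3S)-5-hydroxy-2,3-dimethyl-6-(3-methylbut-2-en-1-yl)-4-oxo-7-[tri(propan-2-yl)silyl]oxy-3,4-dihydro-2H-chromene-8-carbaldehyde | CC(C)=CCc1c(O[Si](C(C)C)(C(C)C)C(C)C)c(C=O)c2O[C@H](C)[C@H](C)C(=O)c2c1O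
F4 | step 14 | methyl (2E)-3-[(2R,3S)-5-hydroxy-2,3-dimethyl-6-(3-methylbut-2-en-1-yl)-4-oxo-7-[tri(propan-2-yl)silyl]oxy-3,4-dihydro-2H-chromen-8-yl]prop-2-enoate | COC(=O)/C=C/c1c(O[Si](C(C)C)(C(C)C)C(C)C)c(CC=C(C)C)c(O)c2c1O[C@H](C)[C@H](C)C2=O
F5 | step 10 | methyl (3R)-3-{1-(dimethylamino)-3-[(2R,3S)-2,3-dimethyl-4-oxo-3,4-dihydro-2H-pyran-6-yl]-3-oxoprop-1-en-2-yl}hexanoate | CCC[C@H](CC(=O)OC)C(=CN(C)C)C(=O)C1=CC(=O)[C@@H](C)[C@@H](C)O1
F6 | step 13 | 4-methylpent-3-enal | CC(C)=CCC=O
F7 | step 13 | 1,1-dibromo-5-methylhexa-1,4-diene | CC(C)=CCC=C(Br)Br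
F8 | step 13 | (5-methylhex-4-en-1-yn-1-yl)lithium | [Li]C#CCC=C(C)C
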